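**Plan**

1. Cuts (labdane numbering): the C13(=C16)–C14=C15 diene goes back to a C13≡C14 alkyne plus ethylene, C11–C12 to a C11 triflate plus a propargyl anion, and the C6 and C8 oxygens to a C6=C7 alkene.
2. Core cut, C5–C10 and C8–C9 together: C5–C10 is the bond common to rings A and B, and beside it ring B holds C8, C9 and the fully substituted C10 in sequence, so a C5=C6–C7=C8 diene and a C9=C10 enoate linked by the C1–C4 chain close both rings in one intramolecular Diels–Alder reaction.
3. Forward: the chain is built around the C4 quaternary carbon (malonate alkylation, then diene and enoate olefinations), rings A and B arise together in the cycloaddition, C11 is then extended, ring B is oxygenated and the diene is unmasked last.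
4. Stereochemistry: C4 from enzymatic desymmetrisation of a prochiral malonate; C5, C9 and C10 (C8 transiently) from the cycloaddition through alkene geometry, endo mode and the C4-biased chair tether; C6 from osmylation and C8 from epoxidation, both on the H5 face, the latter followed by hydride opening at C7.

Key step: step 11

Remark on numbering: labdane numbering is used (decalin C1–C10, C11 on C9, C17 on C8, C18 and C19 on C4, C20 on C10); "C20 face" is the face carrying the C10 methyl, "H5 face" the opposite one.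

Assumption: pig liver esterase is taken to give the (2R)-half ester 4, the sense usual for 2-methylmalonates with a longer second chain; were the (2S)-acid formed, the ester would be reduced first (LiBH4) and the acid second, which leads to the same aldehyde 8.

**Route**

Step 1
Reactants: 1 dimethyl 2-methylpropanedioate; 2 2-(3-chloropropyl)-2-methyl-1,3-dioxolane
Product: 3 dimethyl 2-methyl-2-[3-(2-methyl-1,3-dioxolan-2-yl)propyl]propanedioate
Conditions: NaH, NaI (cat.), DMF, 0 → 70 °C
Reagents that add atoms: none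
Why: Malonic ester alkylation (SN2 of the sodium enolate on the primary chloride under iodide catalysis) creates the quaternary, still prochiral carbon that becomes C4, with the later C10 ketone kept as its dioxolane.

Step 2
Reactants: 3 dimethyl 2-methyl-2-[3-(2-methyl-1,3-dioxolan-2-yl)propyl]propanedioate
Product: 4 (2R)-2-(methoxycarbonyl)-2-methyl-5-(2-methyl-1,3-dioxolan-2-yl)pentanoic acid
Conditions: pig liver esterase, 0.1 M phosphate buffer pH 7.5, 1 M NaOH (pH-stat), 25 °C; then cold 1 M HCl to pH 3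
Reagents that add atoms: water, O
Why: Enzymatic desymmetrising hydrolysis of one of the two enantiotopic methyl esters sets C4, the only stereocentre made before the cycloaddition, and leaves two carbonyl groups that can be told apart chemically.

Step 3
Reactants: 4 (2R)-2-(methoxycarbonyl)-2-methyl-5-(2-methyl-1,3-dioxolan-2-yl)pentanoic acid
Product: 5 methyl (2R)-2-(hydroxymethyl)-2-methyl-5-(2-methyl-1,3-dioxolan-2-yl)pentanoate
Conditions: BH3·SMe2, THF, 0 → 23 °C
Reagents that add atoms: none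
Why: Chemoselective borane reduction converts the carboxylic acid, which reacts much faster than the ester, into the C18 hydroxymethyl group without touching the quaternary centre.

Step 4
Reactants: 5 methyl (2R)-2-(hydroxymethyl)-2-methyl-5-(2-methyl-1,3-dioxolan-2-yl)pentanoate
Product: 6 methyl (2R)-2-{[tert-butyl(diphenyl)silyl]oxymethyl}-2-methyl-5-(2-methyl-1,3-dioxolan-2-yl)pentanoate
Conditions: TBDPSCl, imidazole, DMF, 23 °C
Reagents that add atoms: tert-butyl(chloro)diphenylsilane, CC(C)(C)[Si](Cl)(c1ccccc1)c1ccccc1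
Why: Silylation of the primary alcohol gives a bulky ether that withstands the bases, hydrides, Lewis acid and oxidants used later and enlarges the C18 arm for the facial bias in the cycloaddition.

Step 5
Reactants: 6 methyl (2R)-2-{[tert-butyl(diphenyl)silyl]oxymethyl}-2-methyl-5-(2-methyl-1,3-dioxolan-2-yl)pentanoate
Product: 7 (2S)-2-{[tert-butyl(diphenyl)silyl]oxymethyl}-2-methyl-5-(2-methyl-1,3-dioxolan-2-yl)pentan-1-ol
Conditions: i-Bu2AlH (2.5 equiv), CH2Cl2, −78 → 0 °C
Reagents that add atoms: none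
Why: Hydride reduction of the hindered ester is taken fully to the primary alcohol, which is more reliable than stopping at the aldehyde, and leaves dioxolane and silyl ether intact.

Step 6
Reactants: 7 (2S)-2-{[tert-butyl(diphenyl)silyl]oxymethyl}-2-methyl-5-(2-methyl-1,3-dioxolan-2-yl)pentan-1-ol
Product: 8 (2R)-2-{[tert-butyl(diphenyl)silyl]oxymethyl}-2-methyl-5-(2-methyl-1,3-dioxolan-2-yl)pentanal
Conditions: Dess–Martin periodinane, CH2Cl2, 23 °C
Reagents that add atoms: none
Why: Dess–Martin oxidation gives the non-enolisable aldehyde (the future C5) with no risk to the adjacent quaternary centre.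

Step 7
Reactants: 9 (2E)-1-bromobut-2-ene
Product: 10 diethyl [(2E)-but-2-en-1-yl]phosphonate
Conditions: P(OEt)3, neat, 130 °C
Reagents that add atoms: triethyl phosphite, CCOP(OCC)OCC
Why: Michaelis–Arbuzov reaction (SN2 attack of phosphorus at the primary allylic carbon, then dealkylation by bromide) gives the crotylphosphonate with the E double bond retained.

Step 8
Reactants: 8 (2R)-2-{[tert-butyl(diphenyl)silyl]oxymethyl}-2-methyl-5-(2-methyl-1,3-dioxolan-2-yl)pentanal; 10 diethyl [(2E)-but-2-en-1-yl]phosphonate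
Product: 11 tert-butyl({(2S,3E,5E)-2-methyl-2-[3-(2-methyl-1,3-dioxolan-2-yl)propyl]hepta-3,5-dien-1-yl}oxy)diphenylsilane
Conditions: n-BuLi, THF, −78 °C; then 8, DMPU, −78 → 23 °C
Reagents that add atoms: none
Why: Horner–Wadsworth–Emmons olefination with the lithiated allylic phosphonate forms C5=C6 with E geometry and carries the crotyl E double bond over, giving the (E,E)-diene next to the unchanged quaternary centre.

Step 9
Reactants: 11 tert-butyl({(2S,3E,5E)-2-methyl-2-[3-(2-methyl-1,3-dioxolan-2-yl)propyl]hepta-3,5-dien-1-yl}oxy)diphenylsilane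
Product: 12 (6S,7E,9E)-6-{[tert-butyl(diphenyl)silyl]oxymethyl}-6-methylundeca-7,9-dien-2-one
Conditions: PPTS (cat.), acetone/H2O, 50 °C
Reagents that add atoms: water, O
Why: Mild acid-catalysed acetal hydrolysis frees the methyl ketone without affecting the silyl ether or the diene.

Step 10
Reactants: 12 (6S,7E,9E)-6-{[tert-butyl(diphenyl)silyl]oxymethyl}-6-methylundeca-7,9-dien-2-one; 13 trimethyl phosphonoacetate
Product: 14 methyl (2E,7S,8E,10E)-7-{[tert-butyl(diphenyl)silyl]oxymethyl}-3,7-dimethyldodeca-2,8,10-trienoate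
Conditions: NaH, THF, 0 → 65 °C
Reagents that add atoms: none
Why: Horner–Wadsworth–Emmons olefination of the methyl ketone should favour the (2E)-enoate (ester trans to the longer chain), and the minor (2Z) isomer is removed by chromatography because the enoate geometry later fixes C9 relative to C10.

Step 11
Reactants: 14 methyl (2E,7S,8E,10E)-7-{[tert-butyl(diphenyl)silyl]oxymethyl}-3,7-dimethyldodeca-2,8,10-trienoate
Product: 15 methyl (4S,5S,8R,9R,10R)-18-{[tert-butyl(diphenyl)silyl]oxy}-12,13,14,15,16-pentanorlabd-6-en-11-oate (trans-fused octalin; C11 ester, C17, C19 and C20 on one face, H5 and H8 on the other)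
Conditions: EtAlCl2 (1.2 equiv), CH2Cl2, −20 → 23 °C; 1 M HCl quench
Reagents that add atoms: none
Why: Coordination of EtAlCl2 to the ester carbonyl lowers the enoate LUMO, and the C5=C6–C7=C8 diene then adds suprafacially to C9=C10 in a concerted, asynchronous [4+2] cycloaddition, the closest known reaction type being the Lewis acid-promoted type 1 intramolecular Diels–Alder reaction of 2,8,10-trienoates to trans-fused octalins. Ring B closes as the new cyclohexene through the C5–C10 and C8–C9 bonds, and ring A closes in the same event as the six-membered carbocycle that the C1–C4 tether completes across the new C5–C10 bond, the tether folding as a chair. The configurations at C9 and C10 follow from the (E)-enoate (C11 cis to the C10 methyl), and that at C8 from the (E,E)-diene combined with the ester-endo arrangement (C17 cis to C11, H8 cis to H5). C5 is set by the endo, tether-exo transition state, which puts H5 trans to the C10 methyl and so gives the trans ring fusion. The step needs endo selectivity, which the Lewis acid raises, and discrimination of the two diene faces by the existing C4 centre, which rests on the chair tether in which the C19 methyl, the smaller C4 substituent, takes the axial position on the C20 face and the silyloxymethyl arm the equatorial one. The gem-disubstituted C4 also favours the folded reactive conformer, which offsets the low reactivity of the beta-methyl enoate.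

Step 12
Reactants: 15 methyl (4S,5S,8R,9R,10R)-18-{[tert-butyl(diphenyl)silyl]oxy}-12,13,14,15,16-pentanorlabd-6-en-11-oate
Product: 16 (4S,5S,8R,9R,10R)-18-{[tert-butyl(diphenyl)silyl]oxy}-12,13,14,15,16-pentanorlabd-6-en-11-ol
Conditions: LiAlH4, THF, 0 °C
Reagents that add atoms: none
Why: LiAlH4 reduction of the C11 ester gives the primary alcohol, with no stereocentre involved and the silyl ether and isolated alkene inert.

Step 13
Reactants: 16 (4S,5S,8R,9R,10R)-18-{[tert-butyl(diphenyl)silyl]oxy}-12,13,14,15,16-pentanorlabd-6-en-11-ol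
Product: 17 (4S,5S,8R,9R,10R)-18-{[tert-butyl(diphenyl)silyl]oxy}-12,13,14,15,16-pentanorlabd-6-en-11-yl trifluoromethanesulfonate
Conditions: Tf2O, pyridine, CH2Cl2, −78 → −20 °C; used at once
Reagents that add atoms: trifluoromethanesulfonic anhydride, O=S(=O)(OS(=O)(=O)C(F)(F)F)C(F)(F)F
Why: Triflation turns the beta-branched primary alcohol into the most reactive sulfonate, which is what SN2 at the congested C11 requires.

Step 14
Reactants: 17 (4S,5S,8R,9R,10R)-18-{[tert-butyl(diphenyl)silyl]oxy}-12,13,14,15,16-pentanorlabd-6-en-11-yl trifluoromethanesulfonate; 18 1-(trimethylsilyl)prop-1-yne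
Product: 19 (4S,5S,8R,9R,10S)-18-{[tert-butyl(diphenyl)silyl]oxy}-14-(trimethylsilyl)-15,16-dinorlabd-6-en-13-yne
Conditions: 18, n-BuLi, THF, −20 °C; then 17, −78 → 0 °C
Reagents that add atoms: none
Why: SN2 alkylation of 3-lithio-1-(trimethylsilyl)propyne, a propargyl anion that reacts at its CH2 terminus, by the primary triflate forms C11–C12 and installs the silyl-capped alkyne that masks the diene.

Step 15
Reactants: 19 (4S,5S,8R,9R,10S)-18-{[tert-butyl(diphenyl)silyl]oxy}-14-(trimethylsilyl)-15,16-dinorlabd-6-en-13-yne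
Product: 20 (4S,5S,6S,7R,8S,9R,10S)-18-{[tert-butyl(diphenyl)silyl]oxy}-14-(trimethylsilyl)-15,16-dinorlabd-13-yne-6,7-diol (both hydroxyls on the H5 face)
Conditions: K2OsO4·2H2O (cat.), NMO, acetone/H2O, 23 °C
Reagents that add atoms: N-methylmorpholine N-oxide, C[N+]1([O-])CCOCC1; water, O
Why: Osmium-catalysed syn dihydroxylation of the only alkene takes place on the H5 face because the C20 face is blocked by the axial C19 and C20 methyls and the pseudoaxial C17 methyl, which sets C6 with an equatorial oxygen and places the C7 hydroxyl axial and cis to H8.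

Step 16
Reactants: 20 (4S,5S,6S,7R,8S,9R,10S)-18-{[tert-butyl(diphenyl)silyl]oxy}-14-(trimethylsilyl)-15,16-dinorlabd-13-yne-6,7-diol
Product: 22 (4S,5S,6S,7R,8S,9R,10S)-18-{[tert-butyl(diphenyl)silyl]oxy}-7-hydroxy-14-(trimethylsilyl)-15,16-dinorlabd-13-yn-6-yl benzoate, via dibutylstannylene acetal 21 (not isolated)
Conditions: Bu2SnO, toluene, reflux (−H2O); then BzCl, 0 → 23 °C
Reagents that add atoms: benzoyl chloride, O=C(Cl)c1ccccc1; dibutyltin oxide, CCCC[Sn](=O)CCCC (tin stays only in 21)
Why: Stannylene-mediated regioselective acylation, which in cis-1,2-diols on six-membered rings directs the acyl group to the equatorial oxygen, protects O6 and leaves the axial C7 hydroxyl free.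

Step 17
Reactants: 22 (4S,5S,6S,7R,8S,9R,10S)-18-{[tert-butyl(diphenyl)silyl]oxy}-7-hydroxy-14-(trimethylsilyl)-15,16-dinorlabd-13-yn-6-yl benzoate
Product: 23 (4S,5S,6R,9R,10S)-18-{[tert-butyl(diphenyl)silyl]oxy}-14-(trimethylsilyl)-15,16-dinorlabd-7-en-13-yn-6-yl benzoate
Conditions: Burgess reagent, toluene, 70 °C
Reagents that add atoms: none
Why: Burgess dehydration is a thermal syn elimination of the sulfamate ester, and since the only hydrogen cis to the axial C7 oxygen is H8 (H6 is trans) the C7=C8 alkene should form regiospecifically.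

Step 18
Reactants: 23 (4S,5S,6R,9R,10S)-18-{[tert-butyl(diphenyl)silyl]oxy}-14-(trimethylsilyl)-15,16-dinorlabd-7-en-13-yn-6-yl benzoate
Product: 24 (4S,5S,6S,7S,8R,9S,10R)-18-{[tert-butyl(diphenyl)silyl]oxy}-7,8-epoxy-14-(trimethylsilyl)-15,16-dinorlabd-13-yn-6-yl benzoate (epoxide oxygen on the H5 face)
Conditions: mCPBA, CH2Cl2, 0 °C
Reagents that add atoms: 3-chloroperoxybenzoic acid, O=C(OO)c1cccc(Cl)c1
Why: Prilezhaev epoxidation of the trisubstituted alkene (the silyl alkyne is inert) occurs on the H5 face, opposite the axial C10 methyl that shields C8, which places the C8 oxygen equatorial and the C17 methyl axial as the target requires.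

Step 19
Reactants: 24 (4S,5S,6S,7S,8R,9S,10R)-18-{[tert-butyl(diphenyl)silyl]oxy}-7,8-epoxy-14-(trimethylsilyl)-15,16-dinorlabd-13-yn-6-yl benzoate
Product: 26 (4S,5S,6R,8S,9S,10R)-18-{[tert-butyl(diphenyl)silyl]oxy}-15,16-dinorlabd-13-yne-6,8-diol, via silylated diol 25 (not isolated)
Conditions: LiBHEt3, THF, 0 → 40 °C; then MeOH, K2CO3, 23 °C
Reagents that add atoms: none
Why: Hydride opens the trisubstituted epoxide by SN2 attack at the less substituted C7, so the C8–O bond and its configuration are kept, the benzoate is reduced off in the same operation, and the methanolic carbonate then protodesilylates the alkyne.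

Step 20
Reactants: 26 (4S,5S,6R,8S,9S,10R)-18-{[tert-butyl(diphenyl)silyl]oxy}-15,16-dinorlabd-13-yne-6,8-diol
Product: 27 (4S,5S,6R,8S,9S,10R)-18-{[tert-butyl(diphenyl)silyl]oxy}-8-hydroxy-15,16-dinorlabd-13-yn-6-yl acetate
Conditions: Ac2O, DMAP (cat.), pyridine, CH2Cl2, 23 °C
Reagents that add atoms: acetic anhydride, CC(=O)OC(C)=O
Why: DMAP-catalysed acetylation esterifies the secondary C6 hydroxyl, while the tertiary C8 hydroxyl does not react under these conditions.

Step 21
Reactants: 27 (4S,5S,6R,8S,9S,10R)-18-{[tert-butyl(diphenyl)silyl]oxy}-8-hydroxy-15,16-dinorlabd-13-yn-6-yl acetate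
Product: 28 (4S,5S,6R,8S,9S,10R)-8,18-dihydroxy-15,16-dinorlabd-13-yn-6-yl acetate
Conditions: Bu4NF, AcOH, THF, 23 °C
Reagents that add atoms: none
Why: Fluoride desilylation cleaves the Si–O bond, and the acetic acid buffer keeps the liberated C18 oxygen protonated so that the nearby C6 acetate neither migrates nor is lost.

Step 22
Reactants: 28 (4S,5S,6R,8S,9S,10R)-8,18-dihydroxy-15,16-dinorlabd-13-yn-6-yl acetate; 29 ethene
Product: 30 (4S,5S,6R,8S,9S,10R)-8,18-dihydroxylabda-13(16),14-dien-6-yl acetate (CNP0312185.1)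
Conditions: ethene (1 atm), second-generation Grubbs catalyst RuCl2(=CHPh)(H2IMes)(PCy3) (5 mol%), CH2Cl2, 40 °C
Reagents that add atoms: none
Why: Ruthenium-carbene-catalysed cross enyne metathesis of the terminal alkyne with ethene, a known route to 2-substituted buta-1,3-dienes, adds the two CH2 groups to give the C13(=C16)–C14=C15 diene under neutral conditions that tolerate the free hydroxyls and the acetate.

**Compound list**

1 | dimethyl 2-methylpropanedioate | COC(=O)C(C)C(=O)OC | starting material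
2 | 2-(3-chloropropyl)-2-methyl-1,3-dioxolane | CC1(CCCCl)OCCO1 | starting material
3 | dimethyl 2-methyl-2-[3-(2-methyl-1,3-dioxolan-2-yl)propyl]propanedioate | COC(=O)C(C)(CCCC1(C)OCCO1)C(=O)OC | intermediate
4 | (2R)-2-(methoxycarbonyl)-2-methyl-5-(2-methyl-1,3-dioxolan-2-yl)pentanoic acid | CC1(CCC[C@](C)(C(=O)O)C(=O)OC)OCCO1 | intermediate
5 | methyl (2R)-2-(hydroxymethyl)-2-methyl-5-(2-methyl-1,3-dioxolan-2-yl)pentanoate | CC1(CCC[C@](C)(CO)C(=O)OC)OCCO1 | intermediate
6 | methyl (2R)-2-{[tert-butyl(diphenyl)silyl]oxymethyl}-2-methyl-5-(2-methyl-1,3-dioxolan-2-yl)pentanoate | CC1(CCC[C@](C)(CO[Si](c2ccccc2)(c2ccccc2)C(C)(C)C)C(=O)OC)OCCO1 | intermediate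
7 | (2S)-2-{[tert-butyl(diphenyl)silyl]oxymethyl}-2-methyl-5-(2-methyl-1,3-dioxolan-2-yl)pentan-1-ol | CC1(CCC[C@](C)(CO[Si](c2ccccc2)(c2ccccc2)C(C)(C)C)CO)OCCO1 | intermediate
8 | (2R)-2-{[tert-butyl(diphenyl)silyl]oxymethyl}-2-methyl-5-(2-methyl-1,3-dioxolan-2-yl)pentanal | CC1(CCC[C@](C)(CO[Si](c2ccccc2)(c2ccccc2)C(C)(C)C)C=O)OCCO1 | intermediate
9 | (2E)-1-bromobut-2-ene | C/C=C/CBr | starting material
10 | diethyl [(2E)-but-2-en-1-yl]phosphonate | C/C=C/CP(=O)(OCC)OCC | intermediate
11 | tert-butyl({(2S,3E,5E)-2-methyl-2-[3-(2-methyl-1,3-dioxolan-2-yl)propyl]hepta-3,5-dien-1-yl}oxy)diphenylsilane | CC1(CCC[C@](C)(CO[Si](c2ccccc2)(c2ccccc2)C(C)(C)C)/C=C/C=C/C)OCCO1 | intermediate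
12 | (6S,7E,9E)-6-{[tert-butyl(diphenyl)silyl]oxymethyl}-6-methylundeca-7,9-dien-2-one | CC(=O)CCC[C@](C)(CO[Si](c1ccccc1)(c1ccccc1)C(C)(C)C)/C=C/C=C/C | intermediate
13 | trimethyl phosphonoacetate | COC(=O)CP(=O)(OC)OC | starting material
14 | methyl (2E,7S,8E,10E)-7-{[tert-butyl(diphenyl)silyl]oxymethyl}-3,7-dimethyldodeca-2,8,10-trienoate | COC(=O)/C=C(\C)CCC[C@](C)(CO[Si](c1ccccc1)(c1ccccc1)C(C)(C)C)/C=C/C=C/C | intermediate
15 | methyl (4S,5S,8R,9R,10R)-18-{[tert-butyl(diphenyl)silyl]oxy}-12,13,14,15,16-pentanorlabd-6-en-11-oate | COC(=O)[C@H]1[C@]2(C)CCC[C@](C)(CO[Si](c3ccccc3)(c3ccccc3)C(C)(C)C)[C@H]2C=C[C@H]1C | intermediate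
16 | (4S,5S,8R,9R,10R)-18-{[tert-butyl(diphenyl)silyl]oxy}-12,13,14,15,16-pentanorlabd-6-en-11-ol | OC[C@H]1[C@]2(C)CCC[C@](C)(CO[Si](c3ccccc3)(c3ccccc3)C(C)(C)C)[C@H]2C=C[C@H]1C | intermediate
17 | (4S,5S,8R,9R,10R)-18-{[tert-butyl(diphenyl)silyl]oxy}-12,13,14,15,16-pentanorlabd-6-en-11-yl trifluoromethanesulfonate | O=S(=O)(OC[C@H]1[C@]2(C)CCC[C@](C)(CO[Si](c3ccccc3)(c3ccccc3)C(C)(C)C)[C@H]2C=C[C@H]1C)C(F)(F)F | intermediate
18 | 1-(trimethylsilyl)prop-1-yne | CC#C[Si](C)(C)C | starting material
19 | (4S,5S,8R,9R,10S)-18-{[tert-butyl(diphenyl)silyl]oxy}-14-(trimethylsilyl)-15,16-dinorlabd-6-en-13-yne | C[Si](C)(C)C#CCC[C@H]1[C@]2(C)CCC[C@](C)(CO[Si](c3ccccc3)(c3ccccc3)C(C)(C)C)[C@H]2C=C[C@H]1C | intermediate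
20 | (4S,5S,6S,7R,8S,9R,10S)-18-{[tert-butyl(diphenyl)silyl]oxy}-14-(trimethylsilyl)-15,16-dinorlabd-13-yne-6,7-diol | C[Si](C)(C)C#CCC[C@H]1[C@]2(C)CCC[C@](C)(CO[Si](c3ccccc3)(c3ccccc3)C(C)(C)C)[C@H]2[C@H](O)[C@H](O)[C@H]1C | intermediate
21 | 6,7-O-dibutylstannylene acetal of diol 20 (2,2-dibutyl-1,3,2-dioxastannolane fused at C6–C7 on the H5 face) | C[Si](C)(C)C#CCC[C@H]1[C@]2(C)CCC[C@](C)(CO[Si](c3ccccc3)(c3ccccc3)C(C)(C)C)[C@H]2[C@@H]3O[Sn](CCCC)(CCCC)O[C@@H]3[C@H]1C | intermediate
22 | (4S,5S,6S,7R,8S,9R,10S)-18-{[tert-butyl(diphenyl)silyl]oxy}-7-hydroxy-14-(trimethylsilyl)-15,16-dinorlabd-13-yn-6-yl benzoate | C[Si](C)(C)C#CCC[C@H]1[C@]2(C)CCC[C@](C)(CO[Si](c3ccccc3)(c3ccccc3)C(C)(C)C)[C@H]2[C@H](OC(=O)c3ccccc3)[C@H](O)[C@H]1C | intermediate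
23 | (4S,5S,6R,9R,10S)-18-{[tert-butyl(diphenyl)silyl]oxy}-14-(trimethylsilyl)-15,16-dinorlabd-7-en-13-yn-6-yl benzoate | C[Si](C)(C)C#CCC[C@H]1[C@]2(C)CCC[C@](C)(CO[Si](c3ccccc3)(c3ccccc3)C(C)(C)C)[C@H]2[C@H](OC(=O)c3ccccc3)C=C1C | intermediate
24 | (4S,5S,6S,7S,8R,9S,10R)-18-{[tert-butyl(diphenyl)silyl]oxy}-7,8-epoxy-14-(trimethylsilyl)-15,16-dinorlabd-13-yn-6-yl benzoate | C[Si](C)(C)C#CCC[C@H]1[C@]2(C)CCC[C@](C)(CO[Si](c3ccccc3)(c3ccccc3)C(C)(C)C)[C@H]2[C@H](OC(=O)c3ccccc3)[C@@H]3O[C@@]31C | intermediate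
25 | (4S,5S,6R,8S,9S,10R)-18-{[tert-butyl(diphenyl)silyl]oxy}-14-(trimethylsilyl)-15,16-dinorlabd-13-yne-6,8-diol | C[Si](C)(C)C#CCC[C@H]1[C@]2(C)CCC[C@](C)(CO[Si](c3ccccc3)(c3ccccc3)C(C)(C)C)[C@H]2[C@H](O)C[C@]1(C)O | intermediate
26 | (4S,5S,6R,8S,9S,10R)-18-{[tert-butyl(diphenyl)silyl]oxy}-15,16-dinorlabd-13-yne-6,8-diol | C#CCC[C@H]1[C@]2(C)CCC[C@](C)(CO[Si](c3ccccc3)(c3ccccc3)C(C)(C)C)[C@H]2[C@H](O)C[C@]1(C)O | intermediate
27 | (4S,5S,6R,8S,9S,10R)-18-{[tert-butyl(diphenyl)silyl]oxy}-8-hydroxy-15,16-dinorlabd-13-yn-6-yl acetate | C#CCC[C@H]1[C@]2(C)CCC[C@](C)(CO[Si](c3ccccc3)(c3ccccc3)C(C)(C)C)[C@H]2[C@H](OC(C)=O)C[C@]1(C)O | intermediate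
28 | (4S,5S,6R,8S,9S,10R)-8,18-dihydroxy-15,16-dinorlabd-13-yn-6-yl acetate | C#CCC[C@H]1[C@]2(C)CCC[C@](C)(CO)[C@H]2[C@H](OC(C)=O)C[C@]1(C)O | intermediate
29 | ethene | C=C | starting material
30 | (4S,5S,6R,8S,9S,10R)-8,18-dihydroxylabda-13(16),14-dien-6-yl acetate | C=CC(=C)CC[C@H]1[C@]2(C)CCC[C@](C)(CO)[C@H]2[C@H](OC(C)=O)C[C@]1(C)O | target

**Step count and risks**

Total steps: 22. Longest linear sequence: 21 (steps 1–6 and 8–22; step 7 is a one-step side branch).

Steps most likely to fail: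

1. Step 11. The cycloaddition may be too slow for the doubly beta-substituted enoate, may leak through the exo mode to the cis-fused skeleton, or may distinguish the two diene faces only weakly because methyl and silyloxymethyl at C4 differ little near the reacting carbons. The fallback sets out from 14 and returns at 16. The ester is saponified (LiOH, THF/MeOH/H2O, 50 °C) to the trienoic acid F1. This is converted through its mixed pivalic anhydride (PivCl, Et3N, THF, −20 °C) and the lithium salt of (R)-4-benzyl-1,3-oxazolidin-2-one into the N-enoyl oxazolidinone F2. Me2AlCl (1.5 equiv, CH2Cl2, −30 °C) then gives a two-point-bound cationic dienophile, far more reactive than the ester complex, whose benzyl group blocks the enoate face that would lead to the unwanted C9/C10 series. Auxiliary and C4 centre therefore act in the same sense and should give the imide cycloadduct F3. Reductive removal of the auxiliary (LiBH4, THF/MeOH, 0 °C) leads straight to alcohol 16.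

2. Step 16. Acylation at the axial oxygen, double acylation or benzoyl migration between the two cis oxygens would erase the differentiation on which the regiospecific dehydration depends. The fallback sets out from 19 and returns at 25, and needs no differentiation of two hydroxyls. The alkene is epoxidised with mCPBA (CH2Cl2, 0 °C) on the H5 face to the 6,7-epoxide F4. Lithium diethylamide (Et2O/hexane, reflux) then effects the base-induced syn elimination of an epoxide to an allylic alcohol; removal of H8 gives the 7-en-6-ol F5, and competition by H5 is the open point of this sequence. VO(acac)2/t-BuOOH (toluene, 23 °C) delivers the epoxide oxygen cis to the hydroxyl to give the 7,8-epoxy-6-ol F6. LiBHEt3 (THF) opens it at C7 to the silylated diol 25, which is carried on as in step 19.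

3. Step 2. Incomplete discrimination of the enantiotopic ester groups by the esterase would give material of low enantiomeric purity that no later step can upgrade. The fallback sets out from 3 and returns at 4. Half-saponification with KOH (1 equiv, MeOH, 23 °C) gives the racemic half ester F7. Its salt with 1-phenylethanamine (the enantiomer that makes the salt of the (2R)-acid the less soluble one) is recrystallised to constant rotation to give the diastereomerically pure ammonium salt F8. Cold 1 M HCl then releases 4.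

**Further compounds**

F1 | step 11 | trienoic acid, (2E,7S,8E,10E)-7-{[tert-butyl(diphenyl)silyl]oxymethyl}-3,7-dimethyldodeca-2,8,10-trienoic acid | OC(=O)/C=C(\C)CCC[C@](C)(CO[Si](c1ccccc1)(c1ccccc1)C(C)(C)C)/C=C/C=C/C
F2 | step 11 | N-enoyl oxazolidinone, (4R)-4-benzyl-3-[(2E,7S,8E,10E)-7-{[tert-butyl(diphenyl)silyl]oxymethyl}-3,7-dimethyldodeca-2,8,10-trienoyl]-1,3-oxazolidin-2-one | O=C1OC[C@@H](Cc2ccccc2)N1C(=O)/C=C(\C)CCC[C@](C)(CO[Si](c1ccccc1)(c1ccccc1)C(C)(C)C)/C=C/C=C/C
F3 | step 11 | imide cycloadduct, (4R)-4-benzyl-3-[(4S,5S,8R,9R,10R)-18-{[tert-butyl(diphenyl)silyl]oxy}-12,13,14,15,16-pentanorlabd-6-en-11-oyl]-1,3-oxazolidin-2-one | O=C1OC[C@@H](Cc2ccccc2)N1C(=O)[C@H]1[C@]2(C)CCC[C@](C)(CO[Si](c3ccccc3)(c3ccccc3)C(C)(C)C)[C@H]2C=C[C@H]1C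
F4 | step 16 | 6,7-epoxide, (4S,5S,6S,7R,8S,9R,10S)-18-{[tert-butyl(diphenyl)silyl]oxy}-6,7-epoxy-14-(trimethylsilyl)-15,16-dinorlabd-13-yne (oxygen on the H5 face) | C[Si](C)(C)C#CCC[C@H]1[C@]2(C)CCC[C@](C)(CO[Si](c3ccccc3)(c3ccccc3)C(C)(C)C)[C@H]2[C@@H]3O[C@@H]3[C@H]1C
F5 | step 16 | 7-en-6-ol, (4S,5S,6R,9R,10S)-18-{[tert-butyl(diphenyl)silyl]oxy}-14-(trimethylsilyl)-15,16-dinorlabd-7-en-13-yn-6-ol | C[Si](C)(C)C#CCC[C@H]1[C@]2(C)CCC[C@](C)(CO[Si](c3ccccc3)(c3ccccc3)C(C)(C)C)[C@H]2[C@H](O)C=C1C
F6 | step 16 | 7,8-epoxy-6-ol, (4S,5S,6S,7S,8R,9S,10R)-18-{[tert-butyl(diphenyl)silyl]oxy}-7,8-epoxy-14-(trimethylsilyl)-15,16-dinorlabd-13-yn-6-ol | C[Si](C)(C)C#CCC[C@H]1[C@]2(C)CCC[C@](C)(CO[Si](c3ccccc3)(c3ccccc3)C(C)(C)C)[C@H]2[C@H](O)[C@@H]3O[C@@]31C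
F7 | step 2 | racemic half ester, 2-(methoxycarbonyl)-2-methyl-5-(2-methyl-1,3-dioxolan-2-yl)pentanoic acid | CC1(CCCC(C)(C(=O)O)C(=O)OC)OCCO1
F8 | step 2 | ammonium salt, 1-phenylethanaminium (2R)-2-(methoxycarbonyl)-2-methyl-5-(2-methyl-1,3-dioxolan-2-yl)pentanoate (configuration of the amine not encoded in the SMILES) | CC1(CCC[C@](C)(C(=O)[O-])C(=O)OC)OCCO1.CC([NH3+])c1ccccc1
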